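**Retrosynthetic overview**
1. Numbering: C1 (alkene carbon bearing CH3), C2 (alkene CH), C3 (CH2), C4 (quaternary C–CH3), C5 and C6 (CH2), C7 (carbinol carbon bearing isopropyl), C8 (ring-fusion CH), C9 (CH–O-acyl), C10 (CH2 joined to C1). Feature: the seven-membered ring (C1, C2, C3, C4, C8, C9, C10) of the trans-fused bicyclo[5.3.0]decene is a latent cyclohepta-1,4-diene (C1=C2 plus the enol C8=C9), so the C3–C4 bond to quaternary C4 is the σ bond of a Cope rearrangement.
2. C9–O ester ⇒ hindered C9 alcohol + silyl-protected 4-hydroxybenzoic acid; C9 carbinol ⇒ C9 ketone; C8–H ⇒ C8=C9 silyl enol ether.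
3. C3–C4 (key) ⇒ 1-silyloxy-1-cyclopentenyl-2-methyl-2-vinylcyclopropane (C9, C10, C1) ⇒ methylene (C10) transfer to a silyl dienol ether ⇒ crotylation and oxidation of a cyclopentenecarbaldehyde.
4. Cyclopentene ring (C4, C5, C6, C7, C8) ⇒ ozonolysis and aldol ring contraction of (R)-terpinen-4-ol, whose carbinol carbon becomes C7 and steers C4, C8 and C9.
5. Ring order: five-membered ring (step 3), three-membered ring (step 7), seven-membered ring (step 8).

Key step: step 8

Remark on configuration: read from the SMILES, the C4 methyl, the C7 isopropyl group and the C9 acyloxy group lie on one face (β); H8, H9 and the C7 hydroxyl lie on the other (α); the ring fusion is trans, and the target is the (3S,3aS,4R,8aR) isomer in azulene numbering.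
Remark on mixtures: compounds 7, 8, 9 and 12 are expected as stereoisomer mixtures at centres or double bonds that are later erased or equilibrated; their SMILES leave these open, except 12, which is drawn as the reactive cis isomer that leads to 13.
Remark on supply: (R)-(−)-terpinen-4-ol is taken as purchasable in enantioenriched form; its optical purity fixes that of the target. The C7 oxygen is carried as a triethylsilyl ether so that it survives to the last step.

**Route**

Step 1
Reactants: 1 (R)-terpinen-4-ol
Product: 2 (R)-terpinen-4-yl triethylsilyl ether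
Conditions: TESOTf, 2,6-lutidine, CH2Cl2, 0 °C
Reagents that add atoms: triethylsilyl trifluoromethanesulfonate, CC[Si](CC)(CC)OS(=O)(=O)C(F)(F)F
Why: Silylation of a hindered tertiary alcohol with a silyl triflate and a non-nucleophilic base is reliable and leaves the stereocentre untouched.

Step 2
Reactants: 2 (R)-terpinen-4-yl triethylsilyl ether
Product: 3 (3R)-6-oxo-3-(propan-2-yl)-3-(triethylsilyloxy)heptanal
Conditions: O3, CH2Cl2, −78 °C; then PPh3, −78 °C to rt
Reagents that add atoms: ozone, [O-][O+]=O
Why: Ozonolysis with reductive work-up cleaves the only alkene to the methyl ketone and the aldehyde, and the silyl ether blocks retro-aldol loss of the β-oxygen.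

Step 3
Reactants: 3 (3R)-6-oxo-3-(propan-2-yl)-3-(triethylsilyloxy)heptanal
Product: 4 (5S)-2-methyl-5-(propan-2-yl)-5-(triethylsilyloxy)cyclopent-1-ene-1-carbaldehyde
Conditions: piperidine (0.2 equiv), AcOH (0.2 equiv), PhMe, 60 °C
Reagents that add atoms: none
Why: Amine-catalysed intramolecular aldol condensation, in which the aldehyde enamine attacks the methyl ketone (five-membered ring closure) and dehydration gives the conjugated enal; the quaternary C7 cannot epimerise, and mild buffered conditions limit β-elimination of the silyloxy group.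

Step 4
Reactants: 4 (5S)-2-methyl-5-(propan-2-yl)-5-(triethylsilyloxy)cyclopent-1-ene-1-carbaldehyde; 5 crotyl bromide
Product: 7 2-methyl-1-[(5S)-2-methyl-5-(propan-2-yl)-5-(triethylsilyloxy)cyclopent-1-en-1-yl]but-3-en-1-ol (diastereomer mixture), via but-2-enylzinc bromide 6 (not isolated)
Conditions: Zn dust, THF/sat. aq NH4Cl, 0 °C to rt
Reagents that add atoms: none
Why: Barbier crotylation, in which the allylzinc adds 1,2 to the aldehyde through its γ-carbon (SE2′) to give the branched homoallylic alcohol; the two new stereocentres form unselectively and are both erased in steps 5 and 6.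

Step 5
Reactants: 7 homoallylic alcohol
Product: 8 2-methyl-1-[(5S)-2-methyl-5-(propan-2-yl)-5-(triethylsilyloxy)cyclopent-1-en-1-yl]but-3-en-1-one (epimer mixture at the α-carbon)
Conditions: Dess–Martin periodinane, pyridine, CH2Cl2, 0 °C
Reagents that add atoms: none
Why: Dess–Martin oxidation under buffered, non-enolising conditions gives the β,γ-unsaturated ketone without moving the vinyl group into conjugation.

Step 6
Reactants: 8 β,γ-unsaturated ketone
Product: 9 2-methyl-1-[(5S)-2-methyl-5-(propan-2-yl)-5-(triethylsilyloxy)cyclopent-1-en-1-yl]-1-(trimethylsilyloxy)buta-1,3-diene (E/Z mixture at the enol ether bond)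
Conditions: TMSOTf, Et3N, CH2Cl2, −78 to 0 °C
Reagents that add atoms: trimethylsilyl trifluoromethanesulfonate, C[Si](C)(C)OS(=O)(=O)C(F)(F)F
Why: Soft enolisation removes the α-hydrogen that is activated by both the carbonyl and the vinyl group (far more acidic than the vinylogous ring hydrogens) and O-silylation gives the linear silyl dienol ether; its geometry need not be controlled because step 8 is stereoconvergent.

Step 7
Reactants: 9 silyl dienol ether; 10 diiodomethane
Product: 12 (1S,2R)-2-ethenyl-2-methyl-1-[(5S)-2-methyl-5-(propan-2-yl)-5-(triethylsilyloxy)cyclopent-1-en-1-yl]-1-(trimethylsilyloxy)cyclopropane (cyclopentenyl and vinyl cis; formed as a mixture of cyclopropane stereoisomers), via ethyl(iodomethyl)zinc 11 (not isolated)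
Conditions: Et2Zn, CH2Cl2, 0 °C to rt; then pyridine
Reagents that add atoms: none
Why: Furukawa-modified Simmons–Smith cyclopropanation, in which the electrophilic zinc carbenoid adds syn-stereospecifically to the most electron-rich alkene, the C9=C1 silyl enol ether bond, in preference to the terminal vinyl group and the hindered cyclopentene bond; the stereoisomer mixture that results is what step 8 is designed to funnel.

Step 8
Reactants: 12 siloxy divinylcyclopropane
Product: 13 (3S,8aR)-6,8a-dimethyl-3-(propan-2-yl)-3-(triethylsilyloxy)-4-(trimethylsilyloxy)-1,2,3,5,8,8a-hexahydroazulene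
Conditions: PhMe (degassed), Et3N (trace), 130 °C, sealed tube
Reagents that add atoms: none
Why: Heating breaks the C9–C1 cyclopropane bond while the alkene termini C3 and C4 join in a concerted [3,3] shift through a boat transition state with both alkenyl groups over the three-membered ring; the closest known reaction type is the thermal cis-divinylcyclopropane to cyclohepta-1,4-diene rearrangement, known for silyloxy-substituted cyclopropanes and for 2-methylcycloalkenyl partners that end as angular-methyl quaternary carbons. The seven-membered ring (C1, C2, C3, C4, C8, C9, C10) closes by σ-bond formation between the two alkene termini, a sigmatropic ring expansion of the three-membered ring, and the product keeps the C9 oxygen as a silyl enol ether. The new stereocentre C4 is controlled by C7: in the boat the C9–C1 bond must stand perpendicular to the cyclopentene plane, it prefers the face of the C7 silyloxy group over the face of the larger isopropyl group (1,3-strain), and C3 is delivered suprafacially to that same face, which places the C4 methyl cis to the isopropyl group. The step needs this facial selectivity and access to the cis arrangement of the alkenyl groups; both should be secured because the C9–C1 bond, flanked by oxygen and two allylic systems, can undergo reversible homolysis to a stabilised 1,3-diradical at this temperature, so the cyclopropane stereoisomers interconvert and drain through the lowest boat transition state. The inward-pointing C4 methyl slows the [3,3] shift enough for this stereomutation to keep pace, and the trace of amine protects the acid-labile enol ether.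

Step 9
Reactants: 13 bicyclic silyl enol ether
Product: 14 (3S,3aR,8aR)-6,8a-dimethyl-3-(propan-2-yl)-3-(triethylsilyloxy)-2,3,3a,5,8,8a-hexahydroazulen-4(1H)-one (H8 trans to the C4 methyl)
Conditions: Bu4NF, AcOH, THF, −78 °C
Reagents that add atoms: none
Why: Fluoride cleaves the trimethylsilyl enol ether (the hindered tertiary triethylsilyl ether is far slower) and acetic acid protonates C8 at once under kinetic control on the α-face, away from the C4 methyl and the C7 isopropyl group that both stand on the β-face, which sets the trans ring fusion.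

Step 10
Reactants: 14 trans-fused ketone
Product: 15 (3S,3aS,4R,8aR)-6,8a-dimethyl-3-(propan-2-yl)-3-(triethylsilyloxy)-1,2,3,3a,4,5,8,8a-octahydroazulen-4-ol
Conditions: LiBH(s-Bu)3, THF, −78 °C; then H2O
Reagents that add atoms: none
Why: Hydride reduction under steric approach control, in which the bulky borohydride attacks C9 from the open outer (α) side, anti to the pseudo-axial C4 methyl and the isopropyl group, so the new C9–O bond is cis to the C4 methyl and H9 is cis to H8 as in the target; the cold, non-equilibrating conditions avoid epimerisation at C8.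

Step 11
Reactants: 16 4-hydroxybenzoic acid
Product: 18 4-(tert-butyldimethylsilyloxy)benzoic acid, via bis-silylated acid 17 (not isolated)
Conditions: TBSCl (2.5 equiv), imidazole, DMF, rt; then AcOH/THF/H2O, rt
Reagents that add atoms: tert-butyldimethylsilyl chloride, CC(C)(C)[Si](C)(C)Cl
Why: Exhaustive silylation followed by selective hydrolysis of the far more labile silyl ester leaves the aryl silyl ether in place.

Step 12
Reactants: 15 C9 alcohol; 18 4-(tert-butyldimethylsilyloxy)benzoic acid
Product: 20 (3S,3aS,4R,8aR)-6,8a-dimethyl-3-(propan-2-yl)-3-(triethylsilyloxy)-1,2,3,3a,4,5,8,8a-octahydroazulen-4-yl 4-(tert-butyldimethylsilyloxy)benzoate, via mixed anhydride 19 (not isolated)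
Conditions: 18, 2,4,6-Cl3C6H2COCl, Et3N, THF, rt; then 15, DMAP, PhMe, 60 °C
Reagents that add atoms: none
Why: Yamaguchi esterification, in which DMAP opens the mixed anhydride at the unhindered aroyl carbonyl and the resulting acylpyridinium acylates the hindered axial C9 hydroxyl with retention at C9, while the C7 oxygen is blocked as its silyl ether.

Step 13
Reactants: 20 bis-silylated ester
Product: 21 (3S,3aS,4R,8aR)-3-hydroxy-6,8a-dimethyl-3-(propan-2-yl)-1,2,3,3a,4,5,8,8a-octahydroazulen-4-yl 4-hydroxybenzoate (target)
Conditions: Bu4NF, AcOH, THF, 0 to 40 °C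
Reagents that add atoms: none
Why: Fluoride-mediated desilylation cleaves the aryl silyl ether quickly and the tertiary triethylsilyl ether more slowly, and the acetic acid buffer keeps the benzoate, the alkene and the four stereocentres untouched.

**Compound list**
1 | (R)-terpinen-4-ol | CC1=CC[C@@](O)(C(C)C)CC1 | starting material
2 | (R)-terpinen-4-yl triethylsilyl ether | CC1=CC[C@@](O[Si](CC)(CC)CC)(C(C)C)CC1 | intermediate
3 | (3R)-6-oxo-3-(propan-2-yl)-3-(triethylsilyloxy)heptanal | O=CC[C@@](O[Si](CC)(CC)CC)(C(C)C)CCC(C)=O | intermediate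
4 | (5S)-2-methyl-5-(propan-2-yl)-5-(triethylsilyloxy)cyclopent-1-ene-1-carbaldehyde | CC1=C(C=O)[C@@](O[Si](CC)(CC)CC)(C(C)C)CC1 | intermediate
5 | crotyl bromide | C/C=C/CBr | starting material
6 | but-2-enylzinc bromide | C/C=C/C[Zn]Br | intermediate
7 | 2-methyl-1-[(5S)-2-methyl-5-(propan-2-yl)-5-(triethylsilyloxy)cyclopent-1-en-1-yl]but-3-en-1-ol (diastereomer mixture) | CC1=C(C(O)C(C)C=C)[C@@](O[Si](CC)(CC)CC)(C(C)C)CC1 | intermediate
8 | 2-methyl-1-[(5S)-2-methyl-5-(propan-2-yl)-5-(triethylsilyloxy)cyclopent-1-en-1-yl]but-3-en-1-one (epimer mixture) | CC1=C(C(=O)C(C)C=C)[C@@](O[Si](CC)(CC)CC)(C(C)C)CC1 | intermediate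
9 | 2-methyl-1-[(5S)-2-methyl-5-(propan-2-yl)-5-(triethylsilyloxy)cyclopent-1-en-1-yl]-1-(trimethylsilyloxy)buta-1,3-diene (E/Z mixture) | CC1=C(C(O[Si](C)(C)C)=C(C)C=C)[C@@](O[Si](CC)(CC)CC)(C(C)C)CC1 | intermediate
10 | diiodomethane | ICI | starting material
11 | ethyl(iodomethyl)zinc | CC[Zn]CI | intermediate
12 | (1S,2R)-2-ethenyl-2-methyl-1-[(5S)-2-methyl-5-(propan-2-yl)-5-(triethylsilyloxy)cyclopent-1-en-1-yl]-1-(trimethylsilyloxy)cyclopropane | CC1=C([C@]2(O[Si](C)(C)C)C[C@]2(C)C=C)[C@@](O[Si](CC)(CC)CC)(C(C)C)CC1 | intermediate
13 | (3S,8aR)-6,8a-dimethyl-3-(propan-2-yl)-3-(triethylsilyloxy)-4-(trimethylsilyloxy)-1,2,3,5,8,8a-hexahydroazulene | CC1=CC[C@@]2(C)CC[C@](O[Si](CC)(CC)CC)(C(C)C)C2=C(O[Si](C)(C)C)C1 | intermediate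
14 | (3S,3aR,8aR)-6,8a-dimethyl-3-(propan-2-yl)-3-(triethylsilyloxy)-2,3,3a,5,8,8a-hexahydroazulen-4(1H)-one | CC1=CC[C@@]2(C)CC[C@](O[Si](CC)(CC)CC)(C(C)C)[C@@H]2C(=O)C1 | intermediate
15 | (3S,3aS,4R,8aR)-6,8a-dimethyl-3-(propan-2-yl)-3-(triethylsilyloxy)-1,2,3,3a,4,5,8,8a-octahydroazulen-4-ol | CC1=CC[C@@]2(C)CC[C@](O[Si](CC)(CC)CC)(C(C)C)[C@@H]2[C@H](O)C1 | intermediate
16 | 4-hydroxybenzoic acid | OC(=O)c1ccc(O)cc1 | starting material
17 | tert-butyldimethylsilyl 4-(tert-butyldimethylsilyloxy)benzoate | CC(C)(C)[Si](C)(C)OC(=O)c1ccc(O[Si](C)(C)C(C)(C)C)cc1 | intermediate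
18 | 4-(tert-butyldimethylsilyloxy)benzoic acid | OC(=O)c1ccc(O[Si](C)(C)C(C)(C)C)cc1 | intermediate
19 | 4-(tert-butyldimethylsilyloxy)benzoic 2,4,6-trichlorobenzoic anhydride | CC(C)(C)[Si](C)(C)Oc1ccc(cc1)C(=O)OC(=O)c1c(Cl)cc(Cl)cc1Cl | intermediate
20 | (3S,3aS,4R,8aR)-6,8a-dimethyl-3-(propan-2-yl)-3-(triethylsilyloxy)-1,2,3,3a,4,5,8,8a-octahydroazulen-4-yl 4-(tert-butyldimethylsilyloxy)benzoate | CC1=CC[C@@]2(C)CC[C@](O[Si](CC)(CC)CC)(C(C)C)[C@@H]2[C@H](OC(=O)c2ccc(O[Si](C)(C)C(C)(C)C)cc2)C1 | intermediate
21 | (3S,3aS,4R,8aR)-3-hydroxy-6,8a-dimethyl-3-(propan-2-yl)-1,2,3,3a,4,5,8,8a-octahydroazulen-4-yl 4-hydroxybenzoate | CC1=CC[C@@]2(C)CC[C@](O)(C(C)C)[C@@H]2[C@H](OC(=O)c2ccc(O)cc2)C1 | target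

**Step count**
Total steps: 13 (12 in the main line, 1 for the acyl partner).
Longest linear sequence: 12 steps (steps 1–10, 12, 13) from (R)-terpinen-4-ol.

**Steps most likely to fail**

Step 8. The stereomutation of the cyclopropane may be too slow relative to the [3,3] shift, so the stereoisomer mixture from step 7 would be copied into poor facial selectivity at C4. Isomers with the alkenyl groups trans may also be lost through a homo-1,5-hydrogen shift from the C1 methyl group. Fallback by conjugate allylation and ring-closing metathesis, setting out from 4 and returning at 14: addition of 2-methylallylmagnesium chloride to aldehyde 4 (THF, −78 °C) should give the methallyl carbinol F1, and Dess–Martin oxidation the β,γ-unsaturated ketone F2. Hosomi–Sakurai conjugate allylation (allyltrimethylsilane, TiCl4, CH2Cl2, −78 °C) should place the allyl group on C4 anti to the C7 isopropyl group; protonation of the titanium enolate at C8 on the face away from the C4 methyl should then give the C4-allyl ketone F3. Ring-closing metathesis of F3 with the second-generation Grubbs catalyst RuCl2(H2IMes)(PCy3)(=CHPh) (CH2Cl2, 40 °C) forms the C1=C2 bond and gives 14. This path has no cyclopropane stereochemistry to converge, and the C4 epimers are stable ketones that can be separated.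

Step 7. Methylene transfer may go to the terminal vinyl group or occur twice, the crowded tetrasubstituted enol ether may react slowly, and zinc iodide may cleave the silyl enol ether. Fallback by an oxygen-directed samarium carbenoid, setting out from 8 and returning at 12: deprotonation of ketone 8 with LDA (THF, −78 °C) should give the lithium dienolate F4. The samarium carbenoid from CH2I2 and SmI2 (THF, −78 °C to rt), which cyclopropanates only alkenes that carry a metal alkoxide, should convert the enolate C9=C1 bond into the cyclopropanol F5. Silylation (TMSCl, imidazole, CH2Cl2, 0 °C) returns 12.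

Step 9. Protonation may occur from the β-face and give the cis-fused ketone, or the enolate may lose the C7 silyloxy group by β-elimination. Fallback by radical hydrogen-atom transfer in place of enolate protonation, setting out from 13 and returning at 14: N-bromosuccinimide (THF, −78 °C) should convert silyl enol ether 13 into the α-bromo ketone F6. Bu3SnH with AIBN (benzene, 80 °C) should then reduce the C8–Br bond through the planar α-keto radical, which takes hydrogen from the bulky tin hydride on the open α-face and gives 14 with no enolate, so without elimination or epimerisation.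

**Further compounds**
F1 | step 8 | 3-methyl-1-[(5S)-2-methyl-5-(propan-2-yl)-5-(triethylsilyloxy)cyclopent-1-en-1-yl]but-3-en-1-ol | CC1=C(C(O)CC(C)=C)[C@@](O[Si](CC)(CC)CC)(C(C)C)CC1
F2 | step 8 | 3-methyl-1-[(5S)-2-methyl-5-(propan-2-yl)-5-(triethylsilyloxy)cyclopent-1-en-1-yl]but-3-en-1-one | CC1=C(C(=O)CC(C)=C)[C@@](O[Si](CC)(CC)CC)(C(C)C)CC1
F3 | step 8 | 3-methyl-1-[2-methyl-5-(propan-2-yl)-2-(prop-2-enyl)-5-(triethylsilyloxy)cyclopentyl]but-3-en-1-one (allyl cis to the silyloxy group; acyl group cis to the ring methyl and the isopropyl group) | C=CC[C@@]1(C)CC[C@](O[Si](CC)(CC)CC)(C(C)C)[C@@H]1C(=O)CC(C)=C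
F4 | step 7 | lithium dienolate of ketone 8 | CC1=C(C([O-])=C(C)C=C)[C@@](O[Si](CC)(CC)CC)(C(C)C)CC1.[Li+]
F5 | step 7 | (1S,2R)-2-ethenyl-2-methyl-1-[(5S)-2-methyl-5-(propan-2-yl)-5-(triethylsilyloxy)cyclopent-1-en-1-yl]cyclopropan-1-ol | CC1=C([C@]2(O)C[C@]2(C)C=C)[C@@](O[Si](CC)(CC)CC)(C(C)C)CC1
F6 | step 9 | 3a-bromo-6,8a-dimethyl-3-(propan-2-yl)-3-(triethylsilyloxy)-2,3,3a,5,8,8a-hexahydroazulen-4(1H)-one (bromine on the α-face) | CC1=CC[C@@]2(C)CC[C@](O[Si](CC)(CC)CC)(C(C)C)[C@]2(Br)C(=O)C1
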